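At 3.0 h I can read a flask two ways. The first freezes the rate: the south-east run first loses substrate at 1.17 h⁻¹, and held for that long, this rate turns 97.0% of the charge into product. The second freezes the stock: I take this for phase-transfer catalysis with one salt spent per product, which makes salt the limiting reagent wherever it is charged short. The ceiling is then the salt cap, salt charged as a fraction of substrate charged, which for Monday's is 53.3%.

| flask | substrate | salt in the second phase | spent carrier | remark | time | volume of the second phase over the first |
|---|---|---|---|---|---|---|
| south-east | 0.11 M | 0.11 M | 5.2 mM | run made earlier |  |  |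
| south | 0.11 M | 0.29 M | 5.2 mM | run made earlier |  |  |
| south-west | 0.14 M | 0.116 M | 5.2 mM | run made earlier |  |  |
| Tuesday's | 0.040 M | 0.116 M | 20 mM |  | 3.0 h | 1.0 |
| Monday's | 0.15 M | 0.0800 M | 5.2 mM |  | 3.0 h | 1.0 |
| Saturday's | 0.20 M | 0.116 M | 2.5 mM |  | 3.0 h | 1.0 |
| Thursday's | 0.11 M | 0.116 M | 5.2 mM |  | 3.0 h | 1.0 |
| Sunday's | 0.40 M | 0.250 M | 5.2 mM |  | 3.0 h | 1.0 |

- south-east (time / h: product / %, substrate / %): 0.417: 38.9, 61.3; 0.833: 58.8, 39.4; 1.33: 74.5, 25.8; 1.50: 75.4, 22.8; 2.00: 84.2, 17.2; 2.50: 86.9, 13.0; 3.00: 88.5, 10.2
- south (time / h: product / %, substrate / %): 0.417: 42.1, 58.4; 0.833: 67.6, 35.8; 1.33: 81.5, 16.7; 1.50: 84.0, 14.6; 2.00: 91.4, 7.0; 2.50: 96.0, 4.4; 3.00: 96.1, 2.5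
- south-west (time / h: product / %, substrate / %): 0.250: 24.7, 74.8; 0.417: 38.8, 62.4; 0.833: 58.5, 42.8; 1.50: 73.0, 27.7; 3.00: 79.9, 17.9

(readings scatter by 1 percentage point)

- ranking by amount of product, in percent of the substrate charged, from high to low, at 3.0 h (Tuesday's / Monday's / Saturday's / Thursday's / Sunday's)
- the same order at 40 min (Tuesday's / Monday's / Saturday's / Thursday's / Sunday's)
- the amount of product, in percent of the substrate charged of the flask you put first, at 3.0 h
- the amount of product, in percent of the substrate charged of the flask you put last, at 3.0 h

- charges count per volume of the first phase; a concentration in a rate is the amount of a species over the volume of its own phase; every rate counts per litre of the first phase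
- the numbers in the tables scatter by 1 percentage point (one standard deviation)
- the earlier runs hold the two phases in the same ratio of volumes as the flask asked about

The earlier runs show when each way can be trusted. In the south run the cap is 264%, out of the way, and the reading of 96.1% stands close to the frozen rate's 97.0%. In the south-west run the two ways part: the cap is 82.9%, the frozen rate again says 97.0%, and the reading is 79.9%, below the cap. So the frozen rate, higher than that reading, is the one that cheats once salt thins.

The frozen rate still gives a useful time, the time to reach the cap. South-west needs 1.50 h and stops just short of its cap. Monday's needs 0.649 h, less than south-west, so I put it at about 53.3%. Assuming the rate scales with carrier, Saturday's has a cap of 58.0%, runs at 0.564 h⁻¹ and needs 1.54 h, so I expect it to stop a little short of that cap, yet its cap stands above Monday's. Sunday's cap is 62.5%, higher than Saturday's. Thursday's cap is 105%, and its neighbour, the south-east run, reads 88.5%. Tuesday's has a cap of 290% and a rate of 4.51 h⁻¹, the highest of the five, so I put it first and close to full conversion. At 40 min Saturday's frozen rate gives 31.3% against Monday's 54.2%, so with the lowest rate of the five I put Saturday's last; the three middle flasks I can't separate.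

The forecast ranks Tuesday's > Thursday's > Sunday's > Saturday's > Monday's at 3.0 h and Tuesday's > Thursday's > Sunday's > Monday's > Saturday's at 40 min, with 99.8% (98% to 100%) first and 53% (51.5% to 53.6%) last, on the ground that “Salt caps conversion”. Its order at 3.0 h is mine; at 40 min it splits the middle flasks, which I do not.

The flasks rank Tuesday's > Thursday's > Sunday's > Saturday's > Monday's at 3.0 h and Tuesday's > Thursday's > Sunday's > Monday's > Saturday's at 40 min, with Tuesday's at >99.9% and Monday's at 53.3% against its cap of 53.3%.

    2 spent carrier → spent catalyst (k = 0.0220 M⁻¹ s⁻¹)
    substrate + fresh carrier → product + spent carrier (k = 0.0740 M⁻¹ s⁻¹)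
    spent carrier + salt in the second phase ⇌ fresh carrier + spent salt in the second phase (K = 5.60, k = 0.760 M⁻¹ s⁻¹)

In Monday's at 0.268 h, spent carrier goes by the forward salt step at 440 times its rate by the step to spent catalyst. At 3.00 h Monday's holds 0.074% of its salt beside 47% of its substrate. The flask like Monday's but charged with 0.60 M of substrate has a cap of 13.3% and gives 13.3%.

The readings were generated by integration with made-up constants; noise was put on by code.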